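**Plan**

Ring numbering used throughout: O1–O2–C3–C4–C5–C6, with C3 carrying CH2CO2H, C4 carrying CH3, and C6 carrying CH3 and the (2R)-2-methyl-10-phenyldecyl chain.

1. Retrosynthesis: cut the C3–CH2 bond of the acetic acid arm (silyl ketene acetal plus a peroxycarbenium ion at C3). Then cut, in one operation, C5–C4 (aldol) and O2–C3 (peroxy-acetal), using a temporary OH on C5 that is later removed by radical deoxygenation. Then cut C6–O1 (epoxide perhydrolysis), the epoxide CH2 (sulfur ylide) and the chain alkene (cross-metathesis).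
2. Enabling feature: in the 1,2-dioxane ring, C3 is a masked aldehyde carbon once the acetate arm is removed, and C4 is its α-carbon. C5 lies next to the fully substituted peroxide carbon C6, so a C5 aldehyde cannot enolise. Propanal is then the only possible aldol donor, and the C6 hydroperoxide closes the six-membered ring onto the new aldehyde.
3. Forward order: chain (steps 1–3), C6–O1–O2 (steps 4–5), silyl protection and C5 aldehyde (steps 6–8), the only ring (step 9), C5 deoxygenation (steps 10–11), C3 arm (step 12), acid (step 13).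
4. Stereochemistry: the side-chain centre is bought with (R)-citronellic acid. C6 comes from a catalyst-controlled Corey–Chaykovsky epoxidation followed by invertive perhydrolysis. C4 comes from L-proline. C3 is relayed from C4 and C6 by axial attack on the peroxycarbenium ion.

Key step: step 9

Assumption: LaLi3[(S)-binaphthoxide]3 is taken to give the (S)-oxirane 6 from this aliphatic methyl ketone; if the sense is the opposite, the (R)-binaphthoxide complex is used and nothing else changes.

Step 1
Reactants: 1 (3R)-3,7-dimethyloct-6-enoic acid [(R)-citronellic acid]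
Product: 2 (4R)-4,8-dimethylnon-7-en-2-one
Conditions: MeLi (2.2 equiv), Et2O, 0 °C to rt; then H2O
Reagents that add atoms: methyllithium, [Li]C
Why: Addition of an organolithium to a lithium carboxylate stops at the dilithium gem-diolate, which should give the methyl ketone on hydrolysis, and the bought stereocenter is not touched.

Step 2
Reactants: 2 (4R)-4,8-dimethylnon-7-en-2-one; 3 6-phenylhex-1-ene
Product: 4 (4R,7E)-4-methyl-12-phenyldodec-7-en-2-one (E/Z mixture expected, both usable)
Conditions: 3 (3 equiv), second-generation Grubbs catalyst RuCl2(=CHPh)(PCy3)(H2IMes) (5 mol%), CH2Cl2, 40 °C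
Reagents that add atoms: 6-phenylhex-1-ene (3), C=CCCCCc1ccccc1
Why: Olefin cross-metathesis of the prenyl-type terminus with an excess of the terminal alkene releases volatile 2-methylpropene and should give the disubstituted alkene, whose geometry is irrelevant because it is hydrogenated next.

Step 3
Reactants: 4 (4R,7E)-4-methyl-12-phenyldodec-7-en-2-one
Product: 5 (4R)-4-methyl-12-phenyldodecan-2-one
Conditions: H2 (1 atm), Pd/C (10 wt% Pd on carbon), EtOAc, rt
Reagents that add atoms: none
Why: Heterogeneous catalytic hydrogenation should saturate the disubstituted alkene without touching the ketone or the arene.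

Step 4
Reactants: 5 (4R)-4-methyl-12-phenyldodecan-2-one
Product: 6 (2S)-2-methyl-2-[(2R)-2-methyl-10-phenyldecyl]oxirane
Conditions: Me3S(O)I, NaH, THF; LaLi3[(S)-binaphthoxide]3 (5 mol%), tris(2,4,6-trimethoxyphenyl)phosphine oxide (5 mol%), 5 Å molecular sieves, THF, rt
Reagents that add atoms: trimethylsulfoxonium iodide, C[S+](C)(C)=O.[I-]
Why: Catalytic asymmetric Corey–Chaykovsky epoxidation of a methyl ketone, in which the lanthanum–lithium binaphthoxide binds ketone and ylide and should deliver CH2 to one carbonyl face under catalyst control (the remote methyl has little influence), which sets the future C6.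

Step 5
Reactants: 6 (2S)-2-methyl-2-[(2R)-2-methyl-10-phenyldecyl]oxirane
Product: 7 (2R,4R)-2-hydroperoxy-2,4-dimethyl-12-phenyldodecan-1-ol
Conditions: anhydrous ethereal H2O2 (5 equiv), H3PMo12O40 (5 mol%), Et2O, rt
Reagents that add atoms: hydrogen peroxide, OO
Why: Acid-catalysed perhydrolysis of a 2,2-disubstituted epoxide, in which H2O2 should attack the tertiary carbon in a borderline SN2 opening with inversion, so that the (S)-oxirane becomes the (R)-tertiary hydroperoxide and C6–O1–O2 is fixed.

Step 6
Reactants: 7 (2R,4R)-2-hydroperoxy-2,4-dimethyl-12-phenyldodecan-1-ol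
Product: 8 triethyl{[(2R,4R)-2,4-dimethyl-12-phenyl-2-(triethylsilylperoxy)dodecyl]oxy}silane
Conditions: Et3SiCl (2.5 equiv), imidazole (3 equiv), CH2Cl2, 0 °C
Reagents that add atoms: chlorotriethylsilane, CC[Si](Cl)(CC)CC
Why: Silylation of both the hydroperoxide and the alcohol under weakly basic conditions, a monofunctional silyl cap being chosen because acetal-type caps would close a 1,2,4-trioxane with the neighbouring hydroxyl.

Step 7
Reactants: 8 triethyl{[(2R,4R)-2,4-dimethyl-12-phenyl-2-(triethylsilylperoxy)dodecyl]oxy}silane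
Product: 9 (2R,4R)-2,4-dimethyl-12-phenyl-2-(triethylsilylperoxy)dodecan-1-ol
Conditions: PPTS (0.1 equiv), MeOH/CH2Cl2 (1:1), 0 °C
Reagents that add atoms: none
Why: Selective acid-catalysed desilylation, since methanolysis begins with protonation of oxygen and the basic primary alkyl silyl ether should be cleaved well before the much less basic silyl peroxide.

Step 8
Reactants: 9 (2R,4R)-2,4-dimethyl-12-phenyl-2-(triethylsilylperoxy)dodecan-1-ol
Product: 10 (2R,4R)-2,4-dimethyl-12-phenyl-2-(triethylsilylperoxy)dodecanal
Conditions: Dess–Martin periodinane, pyridine, CH2Cl2, 0 °C to rt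
Reagents that add atoms: none
Why: Dess–Martin oxidation of the neopentyl primary alcohol under buffered conditions should give an aldehyde that has no α-hydrogen and therefore can neither enolise nor lose the peroxide by elimination.

Step 9
Reactants: 10 (2R,4R)-2,4-dimethyl-12-phenyl-2-(triethylsilylperoxy)dodecanal; 11 propanal
Product: 14 (4S,5R,6R)-3-methoxy-4,6-dimethyl-6-[(2R)-2-methyl-10-phenyldecyl]-1,2-dioxan-5-ol (mixture of C3 anomers), via aldol adduct 12 (not isolated), via cyclic peroxy-hemiacetal 13 (not isolated)
Conditions: L-proline (0.3 equiv), 11 (3 equiv, syringe pump), DMF, 4 °C; volatiles removed in vacuo; then MeOH, camphorsulfonic acid (0.2 equiv), rt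
Reagents that add atoms: propanal (11), CCC=O; methanol, CO
Why: L-Proline and propanal form the (E)-enamine, which adds through the carboxylic-acid hydrogen-bonded chair transition state to the non-enolisable aldehyde 10 and forms C5–C4 (direct proline-catalysed cross-aldol of two aldehydes is the closest known reaction type); acidic methanol then removes the silyl group from the peroxide, the freed hydroperoxide adds to the new aldehyde carbon C3 and forms O2–C3, and the hemiacetal is exchanged to the methyl acetal (peroxy-acetalisation of a γ-hydroperoxy aldehyde, as known for 1,2-dioxan-3-ols). The 1,2-dioxane ring closes in 6-exo-trig mode by attack of the terminal peroxide oxygen on the C3 carbonyl. C4 is set by the catalyst, because the enamine face syn to the carboxylic acid reacts, which for L-proline should give the (S) configuration of the target whichever aldehyde face is attacked; C5 (anti, R) is a temporary centre and C3 is an anomeric mixture that is erased in step 12. The step needs cross-aldol over self-aldol selectivity, which the absence of α-hydrogens in 10 and the slow addition of propanal should secure, and it needs six-ring peroxy-acetal closure instead of intermolecular 1,2,4-trioxane formation, which the removal of excess propanal before the acid stage and the intramolecular nature of the closure should secure. The catalyst's preference for the Re face of the aldehyde opposes the weak polar Felkin–Anh bias of the α-peroxy centre (its other substituents, CH3 and CH2R, differ little), so any C5 epimer that forms converges in step 11.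

Step 10
Reactants: 14 (4S,5R,6R)-3-methoxy-4,6-dimethyl-6-[(2R)-2-methyl-10-phenyldecyl]-1,2-dioxan-5-ol
Product: 15 O-[(4S,5R,6R)-3-methoxy-4,6-dimethyl-6-[(2R)-2-methyl-10-phenyldecyl]-1,2-dioxan-5-yl] O-phenyl carbonothioate
Conditions: PhOC(S)Cl (2 equiv), pyridine (3 equiv), DMAP (0.2 equiv), CH2Cl2, 0 °C to rt
Reagents that add atoms: O-phenyl chlorothionoformate, S=C(Cl)Oc1ccccc1
Why: Acylation of the hindered secondary alcohol under nucleophilic catalysis should give the thionocarbonate needed for radical deoxygenation, and the weak amine bases should not trigger Kornblum–DeLaMare cleavage of the peroxy-acetal.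

Step 11
Reactants: 15 O-[(4S,5R,6R)-3-methoxy-4,6-dimethyl-6-[(2R)-2-methyl-10-phenyldecyl]-1,2-dioxan-5-yl] O-phenyl carbonothioate
Product: 16 (4S,6R)-3-methoxy-4,6-dimethyl-6-[(2R)-2-methyl-10-phenyldecyl]-1,2-dioxane (mixture of C3 anomers)
Conditions: Bu3SnH (4 equiv, 0.4 M), Et3B (0.3 equiv)/air, toluene, rt
Reagents that add atoms: none
Why: Barton–McCombie deoxygenation, in which the stannyl radical should add to C=S far faster than it attacks the O–O bond, while the endocyclic C5 radical is poorly aligned for homolytic substitution at O1 and is quenched by the concentrated stannane before β-scission, as in tin hydride reductions of β-halo cyclic peroxides; C4 and C6 are untouched.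

Step 12
Reactants: 16 (4S,6R)-3-methoxy-4,6-dimethyl-6-[(2R)-2-methyl-10-phenyldecyl]-1,2-dioxane; 17 tert-butyl[(1-methoxyethenyl)oxy]dimethylsilane
Product: 18 methyl 2-[(3S,4S,6R)-4,6-dimethyl-6-[(2R)-2-methyl-10-phenyldecyl]-1,2-dioxan-3-yl]acetate
Conditions: 17 (3 equiv), TMSOTf (0.2 equiv), CH2Cl2, −78 °C
Reagents that add atoms: tert-butyl[(1-methoxyethenyl)oxy]dimethylsilane (17), C=C(OC)O[Si](C)(C)C(C)(C)C
Why: Mukaiyama-type addition of a silyl ketene acetal to a peroxycarbenium ion, in which the nucleophile should attack C3 axially on the half-chair that keeps C4–CH3 pseudoequatorial and avoids a 1,3-diaxial clash between C4–CH3 and the C6 side chain, that is anti to the axial C6–CH3, which gives the 3,4-cis (3S) arm by substrate control.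

Step 13
Reactants: 18 methyl 2-[(3S,4S,6R)-4,6-dimethyl-6-[(2R)-2-methyl-10-phenyldecyl]-1,2-dioxan-3-yl]acetate
Product: 19 2-[(3S,4S,6R)-4,6-dimethyl-6-[(2R)-2-methyl-10-phenyldecyl]-1,2-dioxan-3-yl]acetic acid
Conditions: LiOH (3 equiv), THF/H2O (3:1), 0 °C to rt; then aq. HCl to pH 3
Reagents that add atoms: lithium hydroxide, [Li+].[OH-]
Why: Saponification of the methyl ester with cold hydroxide should be much faster than enolisation next to the peroxide, so the dialkyl peroxide and the C3 centre are expected to survive and acidification should give the acid.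

**Compound list**

1 | (3R)-3,7-dimethyloct-6-enoic acid [(R)-citronellic acid] | C[C@H](CCC=C(C)C)CC(=O)O | starting material
2 | (4R)-4,8-dimethylnon-7-en-2-one | C[C@H](CCC=C(C)C)CC(C)=O | intermediate
3 | 6-phenylhex-1-ene | C=CCCCCc1ccccc1 | starting material
4 | (4R,7E)-4-methyl-12-phenyldodec-7-en-2-one | C[C@H](CC/C=C/CCCCc1ccccc1)CC(C)=O | intermediate
5 | (4R)-4-methyl-12-phenyldodecan-2-one | C[C@H](CCCCCCCCc1ccccc1)CC(C)=O | intermediate
6 | (2S)-2-methyl-2-[(2R)-2-methyl-10-phenyldecyl]oxirane | C[C@H](CCCCCCCCc1ccccc1)C[C@@]1(C)CO1 | intermediate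
7 | (2R,4R)-2-hydroperoxy-2,4-dimethyl-12-phenyldodecan-1-ol | C[C@H](CCCCCCCCc1ccccc1)C[C@](C)(CO)OO | intermediate
8 | triethyl{[(2R,4R)-2,4-dimethyl-12-phenyl-2-(triethylsilylperoxy)dodecyl]oxy}silane | C[C@H](CCCCCCCCc1ccccc1)C[C@](C)(CO[Si](CC)(CC)CC)OO[Si](CC)(CC)CC | intermediate
9 | (2R,4R)-2,4-dimethyl-12-phenyl-2-(triethylsilylperoxy)dodecan-1-ol | C[C@H](CCCCCCCCc1ccccc1)C[C@](C)(CO)OO[Si](CC)(CC)CC | intermediate
10 | (2R,4R)-2,4-dimethyl-12-phenyl-2-(triethylsilylperoxy)dodecanal | C[C@H](CCCCCCCCc1ccccc1)C[C@](C)(C=O)OO[Si](CC)(CC)CC | intermediate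
11 | propanal | CCC=O | starting material
12 | (2S,3R,4R,6R)-3-hydroxy-2,4,6-trimethyl-14-phenyl-4-(triethylsilylperoxy)tetradecanal (aldol adduct) | C[C@H](CCCCCCCCc1ccccc1)C[C@@](C)(OO[Si](CC)(CC)CC)[C@H](O)[C@H](C)C=O | intermediate
13 | (4S,5R,6R)-4,6-dimethyl-6-[(2R)-2-methyl-10-phenyldecyl]-1,2-dioxane-3,5-diol (cyclic peroxy-hemiacetal, C3 anomers) | C[C@H](CCCCCCCCc1ccccc1)C[C@]1(C)[C@H](O)[C@H](C)C(O)OO1 | intermediate
14 | (4S,5R,6R)-3-methoxy-4,6-dimethyl-6-[(2R)-2-methyl-10-phenyldecyl]-1,2-dioxan-5-ol (C3 anomers) | C[C@H](CCCCCCCCc1ccccc1)C[C@]1(C)[C@H](O)[C@H](C)C(OC)OO1 | intermediate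
15 | O-[(4S,5R,6R)-3-methoxy-4,6-dimethyl-6-[(2R)-2-methyl-10-phenyldecyl]-1,2-dioxan-5-yl] O-phenyl carbonothioate | C[C@H](CCCCCCCCc1ccccc1)C[C@]1(C)[C@H](OC(=S)Oc2ccccc2)[C@H](C)C(OC)OO1 | intermediate
16 | (4S,6R)-3-methoxy-4,6-dimethyl-6-[(2R)-2-methyl-10-phenyldecyl]-1,2-dioxane (C3 anomers) | C[C@H](CCCCCCCCc1ccccc1)C[C@]1(C)C[C@H](C)C(OC)OO1 | intermediate
17 | tert-butyl[(1-methoxyethenyl)oxy]dimethylsilane | C=C(OC)O[Si](C)(C)C(C)(C)C | starting material
18 | methyl 2-[(3S,4S,6R)-4,6-dimethyl-6-[(2R)-2-methyl-10-phenyldecyl]-1,2-dioxan-3-yl]acetate | C[C@H](CCCCCCCCc1ccccc1)C[C@]1(C)C[C@H](C)[C@H](CC(=O)OC)OO1 | intermediate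
19 | 2-[(3S,4S,6R)-4,6-dimethyl-6-[(2R)-2-methyl-10-phenyldecyl]-1,2-dioxan-3-yl]acetic acid | C[C@H](CCCCCCCCc1ccccc1)C[C@]1(C)C[C@H](C)[C@H](CC(=O)O)OO1 | target

Total step count: 13. Longest linear sequence: 13 steps (1 to 19); compounds 3, 11 and 17 are bought.

**Steps most likely to fail**

Step 9. The enamine may fail to add to the congested α-quaternary aldehyde, so that propanal self-condensation takes over; the acid stage may also lose material by retro-aldol cleavage or intermolecular trioxane formation. The fallback sets out from 10 and separates the two bond formations. A reagent-controlled crotylboration is run with the enantiomer of (E)-crotyldiisopinocampheylborane that attacks the Re face of the aldehyde (THF, −78 °C, ethanolamine work-up). It should give the anti homoallylic alcohol (3R,4R,5R,7R)-3,5,7-trimethyl-15-phenyl-5-(triethylsilylperoxy)pentadec-1-en-4-ol F1. Ozonolysis (O3, CH2Cl2/MeOH, −78 °C; Me2S) should then give aldehyde 12, and the acidic methanol stage of step 9 returns to the route at 14.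

Step 11. The stannyl radical may attack the O–O bond, or the C5 radical may undergo β-scission with opening of the peroxide ring. The fallback sets out from 14 and removes the oxygen without a radical chain. Dess–Martin oxidation (pyridine buffer, 0 °C, to limit C4 epimerisation) should give the ketone (4R,6R)-3-methoxy-4,6-dimethyl-6-[(2R)-2-methyl-10-phenyldecyl]-1,2-dioxan-5-one F2. Condensation with TsNHNH2 (MeOH, rt) should give the tosylhydrazone N'-[(4S,6R)-3-methoxy-4,6-dimethyl-6-[(2R)-2-methyl-10-phenyldecyl]-1,2-dioxan-5-ylidene]-4-methylbenzenesulfonohydrazide F3. Reduction with catecholborane (CHCl3, 0 °C) followed by NaOAc·3H2O (50 °C) should deliver the methylene compound through the diazene and come back to the route at 16.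

Step 12. The Lewis acid may trigger heterolysis of the O–O bond (Hock-type fragmentation) instead of loss of methoxide, or the facial selectivity at C3 may be poor. The fallback sets out from 16 and builds the arm by olefination and conjugate addition. Hydrolysis (AcOH/H2O/THF) should give the cyclic peroxy-hemiacetal (4S,6R)-4,6-dimethyl-6-[(2R)-2-methyl-10-phenyldecyl]-1,2-dioxan-3-ol F4, which is in equilibrium with its open hydroperoxy aldehyde. A Wittig reaction with the stabilised ylide Ph3P=CHCO2Me should give the hydroperoxy enoate methyl (2E,4S,6R,8R)-6-hydroperoxy-4,6,8-trimethyl-16-phenylhexadec-2-enoate F5. Amine-mediated intramolecular oxa-Michael addition (Et2NH, CF3CH2OH, rt; 6-exo-trig) should close the ring to 18 together with its C3 epimer, from which 18 is separated, and the route is rejoined at 18.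

Further compounds

F1 | step 9 | (3R,4R,5R,7R)-3,5,7-trimethyl-15-phenyl-5-(triethylsilylperoxy)pentadec-1-en-4-ol | C[C@H](CCCCCCCCc1ccccc1)C[C@@](C)(OO[Si](CC)(CC)CC)[C@H](O)[C@H](C)C=C
F2 | step 11 | (4R,6R)-3-methoxy-4,6-dimethyl-6-[(2R)-2-methyl-10-phenyldecyl]-1,2-dioxan-5-one | C[C@H](CCCCCCCCc1ccccc1)C[C@]1(C)C(=O)[C@H](C)C(OC)OO1
F3 | step 11 | N'-[(4S,6R)-3-methoxy-4,6-dimethyl-6-[(2R)-2-methyl-10-phenyldecyl]-1,2-dioxan-5-ylidene]-4-methylbenzenesulfonohydrazide | C[C@H](CCCCCCCCc1ccccc1)C[C@]1(C)C(=NNS(=O)(=O)c2ccc(C)cc2)[C@H](C)C(OC)OO1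
F4 | step 12 | (4S,6R)-4,6-dimethyl-6-[(2R)-2-methyl-10-phenyldecyl]-1,2-dioxan-3-ol | C[C@H](CCCCCCCCc1ccccc1)C[C@]1(C)C[C@H](C)C(O)OO1
F5 | step 12 | methyl (2E,4S,6R,8R)-6-hydroperoxy-4,6,8-trimethyl-16-phenylhexadec-2-enoate | C[C@H](CCCCCCCCc1ccccc1)C[C@@](C)(OO)C[C@H](C)/C=C/C(=O)OC
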